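**Assumption:** methyl (S)-glycidate, isoprene, benzoic acid and the three Grignard solutions are bought; a telescoped one-pot operation counts as one step. The route is designed on paper and has not been run.

## Retrosynthetic overview

1. Caespitol ⇐ its C3 benzoate **15**; the ring Br/Cl pair is installed last from the cyclohexene of **12**, via a trans-diaxial diol, a tertiary bromide and a bromonium ion opened by chloride.
2. Oxane ring ⇐ 6-endo bromoetherification of tertiary alcohol **11** (tertiary OH onto the prenyl alkene).
3. Oxane C2 ⇐ non-chelation methyl addition to α-benzoyloxy ketone **9**; oxane C3 ⇐ Mitsunobu inversion of ketol **7**.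
4. Cyclohexene ring and its stereocentre ⇐ Diels–Alder of isoprene with α'-hydroxy enone **5** (key step).
5. **5** ⇐ methyl (S)-glycidate (the only bought stereocentre) + isobutenyl and vinyl Grignards. Ring order: cyclohexene first, oxane second.

## Route

**Step 1**
Reactants: **1** methyl (S)-glycidate; **2** (2-methylprop-1-en-1-yl)magnesium bromide
Product: **3** methyl (S)-2-hydroxy-5-methylhex-4-enoate
Conditions: **2** (1.3 equiv), CuI (10 mol %), THF, −40 °C
Reagents that add atoms: (2-methylprop-1-en-1-yl)magnesium bromide, CC(C)=C[Mg]Br
Why: Copper-catalysed Grignard opening of the glycidic ester (SN2 at the unsubstituted C3, faster than ester addition at −40 °C) installs the prenyl terminus and leaves the bought stereocentre untouched.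

**Step 2**
Reactants: **3**; **4** vinylmagnesium bromide
Product: **5** (S)-4-hydroxy-7-methylocta-1,6-dien-3-one
Conditions: MeNHOMe·HCl, i-PrMgCl (3 equiv), THF, −20 °C; then CH2=CHMgBr, −20 → 0 °C; inverse quench into cold 1 M HCl
Reagents that add atoms: vinylmagnesium bromide, C=C[Mg]Br
Why: One-pot Weinreb amide formation and ketone synthesis; the chelated tetrahedral intermediate survives until the acidic quench, so there is no over-addition and the α-stereocentre (as its alkoxide) is not enolised.

**Step 3 (key step)**
Reactants: **5**; **6** isoprene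
Product: **7** (S)-2-hydroxy-5-methyl-1-[(S)-4-methylcyclohex-3-en-1-yl]hex-4-en-1-one
Conditions: isoprene (5 equiv), ZnCl2 (1.1 equiv), CH2Cl2, −40 → −20 °C
Reagents that add atoms: isoprene, C=CC(C)=C
Why: Lewis acid-promoted Diels–Alder cycloaddition with "para" regiochemistry; zinc chelates C=O and the α'-OH, locking an s-cis enone that isoprene attacks on the face anti to the side chain, so the bought (S)-carbinol sets the ring stereocentre as (S).

**Step 4**
Reactants: **7**; **8** benzoic acid
Product: **9** (R)-5-methyl-1-[(S)-4-methylcyclohex-3-en-1-yl]-1-oxohex-4-en-2-yl benzoate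
Conditions: PhCO2H, PPh3, DIAD, THF, 0 °C → rt
Reagents that add atoms: benzoic acid, OC(=O)c1ccccc1
Why: Mitsunobu esterification (SN2, activated by the adjacent carbonyl) inverts the carbinol to (R) and turns it into a poorly chelating benzoate that protects this oxygen until the end.

**Step 5**
Reactants: **9**; **10** methylmagnesium bromide
Product: **11** (2R,3R)-2-hydroxy-6-methyl-2-[(S)-4-methylcyclohex-3-en-1-yl]hept-5-en-3-yl benzoate
Conditions: MeMgBr, CeCl3, THF, −78 °C
Reagents that add atoms: methylmagnesium bromide, C[Mg]Br
Why: Organocerium 1,2-addition is faster at the ketone than at the benzoate and is non-basic; it follows the polar Felkin–Anh/Cornforth model (C–OBz anti to the incoming methyl, attack past H), giving the (2R) tertiary alcohol syn to the benzoate.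

**Step 6**
Reactants: **11**
Product: **12** (2R,3R,5R)-5-bromo-2,6,6-trimethyl-2-[(S)-4-methylcyclohex-3-en-1-yl]oxan-3-yl benzoate
Conditions: NBS (1.05 equiv), (CF3)2CHOH, 0 °C, dark
Reagents that add atoms: N-bromosuccinimide, O=C1CCC(=O)N1Br
Why: Bromoetherification: the bromonium ion of the side-chain alkene is opened 6-endo (Markovnikov) by the tertiary OH through a chair with the cyclohexenyl group and the new C–Br bond equatorial, setting C5 as (R); the benzoate blocks 5-endo closure by O3, and the ring alkene has no chair-like internal trap.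

**Step 7**
Reactants: **12**
Product: **13** (2R,3R,5R)-5-bromo-2-[(1S,3R,4R)-3,4-dihydroxy-4-methylcyclohexyl]-2,6,6-trimethyloxan-3-yl benzoate (trans-diaxial diol: tertiary OH cis, secondary OH trans to the oxanyl group)
Conditions: mCPBA, NaHCO3, CH2Cl2, 0 °C; then 5 % aq. H2SO4, THF, rt
Reagents that add atoms: mCPBA, OOC(=O)c1cccc(Cl)c1; water, O
Why: Prilezhaev epoxidation (face-unselective) then acid-catalysed trans-diaxial (Fürst–Plattner) hydrolysis; the epoxide anti to the C1 substituent opens at the tertiary carbon and the syn epoxide at the secondary carbon, so both converge on one diol, as the limonene oxides do.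

**Step 8**
Reactants: **13**
Product: **14** (2R,3R,5R)-5-bromo-2-[(1S,3R,4R)-4-bromo-3-hydroxy-4-methylcyclohexyl]-2,6,6-trimethyloxan-3-yl benzoate
Conditions: 48 % aq. HBr, CH2Cl2, 0 °C, short contact
Reagents that add atoms: hydrogen bromide, Br
Why: SN1 substitution of the tertiary alcohol with neighbouring-group participation: the antiperiplanar secondary OH closes to a protonated epoxide, which bromide reopens trans-diaxially at the tertiary carbon, so Br replaces the tertiary OH with net retention.

**Step 9**
Reactants: **14**
Product: **15** (2R,3R,5R)-5-bromo-2-[(1S,3S,4S)-3-bromo-4-chloro-4-methylcyclohexyl]-2,6,6-trimethyloxan-3-yl benzoate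
Conditions: SOCl2, pyridine, CH2Cl2, −20 → 0 °C
Reagents that add atoms: thionyl chloride, ClS(Cl)=O
Why: Chlorosulfite ionisation assisted by the antiperiplanar bromine gives the bromonium ion on the face cis to the C1 substituent; chloride opens it at the more substituted carbon (Markovnikov, 1,2-bromine shift), leaving Br on the secondary carbon cis and Cl on the tertiary carbon trans to the side chain (trans-diequatorial, 1S,3S,4S).

**Step 10**
Reactants: **15**
Product: **16** caespitol, (2R,3R,5R)-5-bromo-2-[(1S,3S,4S)-3-bromo-4-chloro-4-methylcyclohexyl]-2,6,6-trimethyloxan-3-ol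
Conditions: DIBAL-H, CH2Cl2, −78 °C
Reagents that add atoms: none
Why: Reductive cleavage of the hindered axial benzoate at −78 °C, where the alkyl halides and the ether are inert and no stereocentre is touched.

## Compound list

1 | methyl (S)-glycidate (methyl (S)-oxirane-2-carboxylate) | COC(=O)[C@@H]1CO1 | starting material
2 | (2-methylprop-1-en-1-yl)magnesium bromide | CC(C)=C[Mg]Br | starting material
3 | methyl (S)-2-hydroxy-5-methylhex-4-enoate | COC(=O)[C@@H](O)CC=C(C)C | intermediate
4 | vinylmagnesium bromide | C=C[Mg]Br | starting material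
5 | (S)-4-hydroxy-7-methylocta-1,6-dien-3-one | C=CC(=O)[C@@H](O)CC=C(C)C | intermediate
6 | isoprene | C=CC(C)=C | starting material
7 | (S)-2-hydroxy-5-methyl-1-[(S)-4-methylcyclohex-3-en-1-yl]hex-4-en-1-one | CC1=CC[C@H](CC1)C(=O)[C@@H](O)CC=C(C)C | intermediate
8 | benzoic acid | OC(=O)c1ccccc1 | starting material
9 | (R)-5-methyl-1-[(S)-4-methylcyclohex-3-en-1-yl]-1-oxohex-4-en-2-yl benzoate | CC1=CC[C@H](CC1)C(=O)[C@H](OC(=O)c1ccccc1)CC=C(C)C | intermediate
10 | methylmagnesium bromide | C[Mg]Br | starting material
11 | (2R,3R)-2-hydroxy-6-methyl-2-[(S)-4-methylcyclohex-3-en-1-yl]hept-5-en-3-yl benzoate | CC1=CC[C@H](CC1)[C@@](C)(O)[C@H](OC(=O)c1ccccc1)CC=C(C)C | intermediate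
12 | (2R,3R,5R)-5-bromo-2,6,6-trimethyl-2-[(S)-4-methylcyclohex-3-en-1-yl]oxan-3-yl benzoate | CC1(C)O[C@](C)([C@@H]2CC=C(C)CC2)[C@H](OC(=O)c3ccccc3)C[C@H]1Br | intermediate
13 | (2R,3R,5R)-5-bromo-2-[(1S,3R,4R)-3,4-dihydroxy-4-methylcyclohexyl]-2,6,6-trimethyloxan-3-yl benzoate | CC1(C)O[C@](C)([C@H]2CC[C@@](C)(O)[C@H](O)C2)[C@H](OC(=O)c3ccccc3)C[C@H]1Br | intermediate
14 | (2R,3R,5R)-5-bromo-2-[(1S,3R,4R)-4-bromo-3-hydroxy-4-methylcyclohexyl]-2,6,6-trimethyloxan-3-yl benzoate | CC1(C)O[C@](C)([C@H]2CC[C@@](C)(Br)[C@H](O)C2)[C@H](OC(=O)c3ccccc3)C[C@H]1Br | intermediate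
15 | (2R,3R,5R)-5-bromo-2-[(1S,3S,4S)-3-bromo-4-chloro-4-methylcyclohexyl]-2,6,6-trimethyloxan-3-yl benzoate | CC1(C)O[C@](C)([C@H]2CC[C@](C)(Cl)[C@@H](Br)C2)[C@H](OC(=O)c3ccccc3)C[C@H]1Br | intermediate
16 | caespitol | CC1(C)O[C@](C)([C@H]2CC[C@](C)(Cl)[C@@H](Br)C2)[C@H](O)C[C@H]1Br | target

## Summary

Total steps: 10. Longest linear sequence: 10 (from methyl (S)-glycidate).

A direct BrCl addition to **12** is not used because trans-diaxial opening would give mainly the wrong ring diastereomer (Cl cis, Br trans to the side chain); steps 7–9 exist to force the bromonium onto the correct face.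

Three steps most likely to fail, each with a fallback that changes the approach:

- **Step 9 (regiochemistry of bromonium opening).** Chloride may attack the secondary carbon instead, giving the trans-diaxial 4-bromo-3-chloro regioisomer. Fallback: do not re-optimise the opening; heat that isomer (or the mixture) in a polar solvent to effect the diaxial → diequatorial 1,2-halogen interchange (dyotropic rearrangement), which leads to the same (1S,3S,4S)-3-bromo-4-chloro array as **15**.
- **Step 8 (tertiary bromide from the diol under strong acid).** Ether cleavage or pinacol-type shift may compete. Fallback: skip the diol; separate the two epoxides from the mCPBA step and open only the epoxide anti to the C1 substituent with Li2NiBr4 (neutral, trans-diaxial at the tertiary carbon) to reach **14**. Return the other epoxide to **12** by deoxygenation (e.g. WCl6/n-BuLi).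
- **Step 5 (Felkin selectivity and benzoate survival).** The acyloxy group may chelate or migrate. Fallback: build the tertiary carbinol by directed epoxidation instead. Methylenate ketone **9** (Petasis), cleave the benzoate, epoxidise the 2-substituted allylic alcohol with VO(acac)2/t-BuOOH (erythro-selective through A1,2 strain, giving the same 2R,3R relationship), open the epoxide at CH2 with LiEt3BH, and re-benzoylate the secondary OH.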